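**Retrosynthetic overview**

1. The (E)-propenal on C7 is traced back to a C7 methyl ester (reduction, benzylic oxidation, two-carbon Wittig extension), so the stereogenic dioxane core is finished first.
2. Feature used: in the 2,3-dihydro-1,4-benzodioxine (O1, C2 carrying the trimethoxyphenyl group, C3 carrying methyl, O4, ring A = C4a to C8a), O1 joins benzylic C2 to C8a. O4 joins C3 to C4a, the ring A carbon para to the C7 chain and lying between C8a and the methoxylated C5.
3. Key disconnection: O1–C2 and O4–C4a are cut together. This gives a 2-bromophenol (oxygen on C8a, bromine on C4a) and a cis aryl/methyl epoxide (C2, C3, O4); one inversion at C2 turns the cis-epoxide into the trans-(2S,3S) dioxane.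
4. The epoxide comes from 3,4,5-trimethoxybenzaldehyde by Z-selective Wittig olefination and (salen)manganese epoxidation. The bromophenol comes from mono-methylation of a symmetric bromoresorcinol ester.
5. Ring order: both benzene rings are purchased; the dioxane ring is the only ring formed (step 4).

Key step: step 4

Remark (assumption): the sense of induction of (R,R)-MnCl(salen) on the (Z)-propenylarene of this route is taken to be that established for cis-β-methylstyrene (epoxide with R configuration at the benzylic carbon); the (S,S)-catalyst would be used should the opposite sense apply.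

**Route**

Step 1
Reactants: 1 methyl 4-bromo-3,5-dihydroxybenzoate
Product: 2 methyl 4-bromo-3-hydroxy-5-methoxybenzoate
Conditions: MeI (1.0 equiv), K2CO3 (1.0 equiv), DMF, 0 °C → rt; chromatography (dimethyl ether removed, 1 recovered and recycled)
Reagents that add atoms: iodomethane, CI
Why: Williamson O-methylation in which the two hydroxyl groups of 1 are equivalent by symmetry, so only the degree of alkylation has to be held back by limiting MeI and base.

Step 2
Reactants: 3 3,4,5-trimethoxybenzaldehyde; 4 ethyltriphenylphosphonium bromide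
Product: 6 (Z)-1,2,3-trimethoxy-5-(prop-1-en-1-yl)benzene, via ethylidenetriphenylphosphorane 5 (not isolated)
Conditions: 4, NaN(SiMe3)2, THF, 0 °C; then 3, −78 °C → rt; AgNO3-impregnated silica to remove (E)-isomer
Reagents that add atoms: none
Why: Wittig olefination with a non-stabilised ylide under lithium-free conditions, where kinetically controlled, irreversible formation of the cis-oxaphosphetane should give mainly the (Z)-alkene.

Step 3
Reactants: 6 (Z)-1,2,3-trimethoxy-5-(prop-1-en-1-yl)benzene
Product: 7 (2S,3R)-2-methyl-3-(3,4,5-trimethoxyphenyl)oxirane (cis)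
Conditions: (R,R)-MnCl(salen) (5 mol%; salen = C36H52N2O2, N,N'-bis(3,5-di-tert-butylsalicylidene)cyclohexane-1,2-diaminate), 4-phenylpyridine N-oxide (20 mol%), aq NaOCl (pH 11.3), CH2Cl2, 0 °C; chromatography on Et3N-treated silica
Reagents that add atoms: sodium hypochlorite, [Na+].[O-]Cl
Why: Jacobsen–Katsuki epoxidation of a cis-1-arylpropene, the best substrate class for this catalyst, in which both stereocentres are set by catalyst control as the chiral diamine backbone and the tert-butyl groups steer side-on approach of the olefin to the oxo species of pentavalent manganese, the N-oxide ligand suppressing the stepwise collapse that would leak trans-epoxide.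

Step 4
Reactants: 2 methyl 4-bromo-3-hydroxy-5-methoxybenzoate; 7 (2S,3R)-2-methyl-3-(3,4,5-trimethoxyphenyl)oxirane
Product: 9 methyl (2S,3S)-5-methoxy-3-methyl-2-(3,4,5-trimethoxyphenyl)-2,3-dihydro-1,4-benzodioxine-7-carboxylate, via ring-opened caesium alkoxide 8 (not isolated)
Conditions: Cs2CO3 (2 equiv), CuI (10 mol%), 1,10-phenanthroline (20 mol%), 4 Å MS, DMF, 80 °C then 110 °C, Ar
Reagents that add atoms: none
Why: The caesium phenoxide of 2 opens epoxide 7 by backside SN2 attack at the benzylic carbon (O1–C2, inversion from R to S) to give alkoxide 8, whose oxygen binds the phenanthroline complex of monovalent copper, which adds oxidatively into the neighbouring C–Br bond (activated by the para ester) and forms O4–C4a by C–O reductive elimination. The closest known reaction type is the copper-catalysed tandem opening of epoxides by 2-halophenols followed by intramolecular Ullmann O-arylation to 2,3-dihydro-1,4-benzodioxines. The dioxane ring closes by intramolecular aryl etherification through a six-membered arrangement (formally 6-exo at the aryl carbon), the alkoxide being held next to the ortho bromide by the new O1–C2 bond. No stereocentre is made from a prochiral atom, since C3 keeps the configuration of the methyl-bearing epoxide carbon and C2 is the inverted benzylic carbon, so substrate control alone turns the (2S,3R)-cis-epoxide into the trans-(2S,3S) product. The step needs attack at the benzylic rather than the methyl-bearing carbon and a clean SN2 course, which the aryl π-system secures by lowering the barrier for benzylic substitution (as in base-mediated phenoxide openings of 3-aryloxiranes), while the carbonate medium without strong Lewis acid and the only weakly cation-stabilising 3,4,5-trimethoxyphenyl ring disfavour ionisation. The regiochemistry on ring A is fixed by the position of bromine in 2, and the temperature staging lets ring opening run ahead of copper-mediated arylation so that intermolecular coupling of 2 with itself stays minor.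

Step 5
Reactants: 9 methyl (2S,3S)-5-methoxy-3-methyl-2-(3,4,5-trimethoxyphenyl)-2,3-dihydro-1,4-benzodioxine-7-carboxylate
Product: 10 [(2S,3S)-5-methoxy-3-methyl-2-(3,4,5-trimethoxyphenyl)-2,3-dihydro-1,4-benzodioxin-7-yl]methanol
Conditions: i-Bu2AlH (2.5 equiv), CH2Cl2, −78 → 0 °C; aq potassium sodium tartrate (KNaC4H4O6) work-up
Reagents that add atoms: none
Why: Hydride reduction of an aryl ester to the benzylic alcohol, which leaves the aryl ethers and the two non-enolisable stereocentres untouched.

Step 6
Reactants: 10 [(2S,3S)-5-methoxy-3-methyl-2-(3,4,5-trimethoxyphenyl)-2,3-dihydro-1,4-benzodioxin-7-yl]methanol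
Product: 11 (2S,3S)-5-methoxy-3-methyl-2-(3,4,5-trimethoxyphenyl)-2,3-dihydro-1,4-benzodioxine-7-carbaldehyde
Conditions: activated MnO2 (10 equiv), CH2Cl2, rt
Reagents that add atoms: none
Why: Chemoselective oxidation of a primary benzylic alcohol by manganese dioxide (tetravalent manganese), which stops at the aldehyde and does not touch the benzylic ether C2–H.

Step 7
Reactants: 11 (2S,3S)-5-methoxy-3-methyl-2-(3,4,5-trimethoxyphenyl)-2,3-dihydro-1,4-benzodioxine-7-carbaldehyde
Product: 12 (2E)-3-[(2S,3S)-5-methoxy-3-methyl-2-(3,4,5-trimethoxyphenyl)-2,3-dihydro-1,4-benzodioxin-7-yl]prop-2-enal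
Conditions: Ph3P=CHCHO (1.3 equiv), toluene, 80 °C
Reagents that add atoms: (triphenylphosphoranylidene)acetaldehyde, O=CC=P(c1ccccc1)(c1ccccc1)c1ccccc1
Why: Wittig olefination with a stabilised formylmethylene ylide, whose reversible addition should favour the (E)-enal, the reaction being stopped once 11 is consumed to limit a second homologation.

**Compound list**

1 | methyl 4-bromo-3,5-dihydroxybenzoate | COC(=O)c1cc(O)c(Br)c(O)c1 | starting material
2 | methyl 4-bromo-3-hydroxy-5-methoxybenzoate | COC(=O)c1cc(O)c(Br)c(OC)c1 | intermediate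
3 | 3,4,5-trimethoxybenzaldehyde | COc1cc(C=O)cc(OC)c1OC | starting material
4 | ethyltriphenylphosphonium bromide | CC[P+](c1ccccc1)(c1ccccc1)c1ccccc1.[Br-] | starting material
5 | ethylidenetriphenylphosphorane (ylide, formed in the flask) | CC=P(c1ccccc1)(c1ccccc1)c1ccccc1 | intermediate
6 | (Z)-1,2,3-trimethoxy-5-(prop-1-en-1-yl)benzene | C/C=C\c1cc(OC)c(OC)c(OC)c1 | intermediate
7 | (2S,3R)-2-methyl-3-(3,4,5-trimethoxyphenyl)oxirane (cis) | C[C@@H]1O[C@@H]1c2cc(OC)c(OC)c(OC)c2 | intermediate
8 | methyl 4-bromo-3-{[(1S,2S)-2-hydroxy-1-(3,4,5-trimethoxyphenyl)propyl]oxy}-5-methoxybenzoate (present as its caesium alkoxide; SMILES of the neutral alcohol) | COC(=O)c1cc(O[C@H]([C@H](C)O)c2cc(OC)c(OC)c(OC)c2)c(Br)c(OC)c1 | intermediate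
9 | methyl (2S,3S)-5-methoxy-3-methyl-2-(3,4,5-trimethoxyphenyl)-2,3-dihydro-1,4-benzodioxine-7-carboxylate (trans) | COc1cc([C@@H]2Oc3cc(C(=O)OC)cc(OC)c3O[C@H]2C)cc(OC)c1OC | intermediate
10 | [(2S,3S)-5-methoxy-3-methyl-2-(3,4,5-trimethoxyphenyl)-2,3-dihydro-1,4-benzodioxin-7-yl]methanol | COc1cc([C@@H]2Oc3cc(CO)cc(OC)c3O[C@H]2C)cc(OC)c1OC | intermediate
11 | (2S,3S)-5-methoxy-3-methyl-2-(3,4,5-trimethoxyphenyl)-2,3-dihydro-1,4-benzodioxine-7-carbaldehyde | COc1cc([C@@H]2Oc3cc(C=O)cc(OC)c3O[C@H]2C)cc(OC)c1OC | intermediate
12 | (2E)-3-[(2S,3S)-5-methoxy-3-methyl-2-(3,4,5-trimethoxyphenyl)-2,3-dihydro-1,4-benzodioxin-7-yl]prop-2-enal | COc1cc([C@@H]2Oc3cc(/C=C/C=O)cc(OC)c3O[C@H]2C)cc(OC)c1OC | target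

**Step count**

Total steps: 7. Longest linear sequence: 6 steps (3 → 6 → 7 → 9 → 10 → 11 → 12; steps 2 to 7).

**Steps most likely to fail**

Step 4. The two epoxide carbons may compete for the phenoxide. Attack at the methyl-bearing carbon followed by ring closure would exchange aryl and methyl between C2 and C3. Fallback, setting out from 6 and returning at 9: the roles of the two phenolic oxygens are exchanged so that this regiochemistry becomes the productive one. Alkene 6 is epoxidised as in step 3 but with (S,S)-MnCl(salen), which should give (2R,3S)-2-methyl-3-(3,4,5-trimethoxyphenyl)oxirane F1. Commercial methyl 3-bromo-4-hydroxy-5-methoxybenzoate (COC(=O)c1cc(Br)c(O)c(OC)c1), whose hydroxyl oxygen is the future O4 on C4a, then takes the place of 2 under the conditions of step 4. SN2 opening of F1 at the methyl-bearing carbon (inversion, R to S) gives methyl 3-bromo-4-{[(1S,2S)-1-hydroxy-1-(3,4,5-trimethoxyphenyl)propan-2-yl]oxy}-5-methoxybenzoate F2 as its alkoxide, not isolated. Copper-catalysed arylation of the benzylic alkoxide at the C–Br bond (retention at C2) closes the same dioxane, 9. Should neither carbon be attacked cleanly, the regiodefined stepwise sequence given below for step 3 would be used.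

Step 3. Enantioface discrimination may be incomplete, and the olefin geometry may be partly lost through stepwise radical collapse at the oxo-manganese stage (leakage to trans-epoxide). The epoxide may also open under acid during isolation. Fallback, setting out from 2 and returning at 8 and then 9: the epoxide is bypassed and the methyl-bearing stereocentre is taken from the lactate pool. Felkin–Anh addition of 3,4,5-trimethoxyphenylmagnesium bromide (COc1cc([Mg]Br)cc(OC)c1OC) to commercial (S)-2-[(tert-butyldimethylsilyl)oxy]propanal (C[C@H](O[Si](C)(C)C(C)(C)C)C=O) in THF at −78 °C should give mainly the anti alcohol (1R,2S)-2-[(tert-butyldimethylsilyl)oxy]-1-(3,4,5-trimethoxyphenyl)propan-1-ol F3, freed from its syn isomer by chromatography. Mitsunobu etherification of phenol 2 with F3 (PPh3, diisopropyl azodicarboxylate, toluene, 0 °C → rt) forms O1–C2 with inversion at the benzylic carbon and gives methyl 4-bromo-3-{[(1S,2S)-2-[(tert-butyldimethylsilyl)oxy]-1-(3,4,5-trimethoxyphenyl)propyl]oxy}-5-methoxybenzoate F4. Bu4NF in THF removes the silyl group to give alcohol 8, here isolated. Alcohol 8 is cyclised to 9 with CuI, 1,10-phenanthroline and Cs2CO3 in toluene at 110 °C.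

Step 7. The product enal is itself an aldehyde and may be olefinated a second time by the ylide, while the electron-rich aldehyde reacts slowly. Fallback, setting out from 11 and returning at 12: Horner–Wadsworth–Emmons reaction of 11 with triethyl phosphonoacetate (NaH, THF, 0 °C) gives ethyl (2E)-3-[(2S,3S)-5-methoxy-3-methyl-2-(3,4,5-trimethoxyphenyl)-2,3-dihydro-1,4-benzodioxin-7-yl]prop-2-enoate F5. Reduction with i-Bu2AlH (CH2Cl2, −78 °C) gives (2E)-3-[(2S,3S)-5-methoxy-3-methyl-2-(3,4,5-trimethoxyphenyl)-2,3-dihydro-1,4-benzodioxin-7-yl]prop-2-en-1-ol F6. Oxidation of the allylic alcohol with MnO2 (CH2Cl2, rt) gives 12.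

**Further compounds**

F1 | step 4 | (2R,3S)-2-methyl-3-(3,4,5-trimethoxyphenyl)oxirane | C[C@H]1O[C@H]1c2cc(OC)c(OC)c(OC)c2
F2 | step 4 | methyl 3-bromo-4-{[(1S,2S)-1-hydroxy-1-(3,4,5-trimethoxyphenyl)propan-2-yl]oxy}-5-methoxybenzoate | COC(=O)c1cc(Br)c(O[C@@H](C)[C@@H](O)c2cc(OC)c(OC)c(OC)c2)c(OC)c1
F3 | step 3 | (1R,2S)-2-[(tert-butyldimethylsilyl)oxy]-1-(3,4,5-trimethoxyphenyl)propan-1-ol | C[C@H](O[Si](C)(C)C(C)(C)C)[C@H](O)c1cc(OC)c(OC)c(OC)c1
F4 | step 3 | methyl 4-bromo-3-{[(1S,2S)-2-[(tert-butyldimethylsilyl)oxy]-1-(3,4,5-trimethoxyphenyl)propyl]oxy}-5-methoxybenzoate | COC(=O)c1cc(O[C@H]([C@H](C)O[Si](C)(C)C(C)(C)C)c2cc(OC)c(OC)c(OC)c2)c(Br)c(OC)c1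
F5 | step 7 | ethyl (2E)-3-[(2S,3S)-5-methoxy-3-methyl-2-(3,4,5-trimethoxyphenyl)-2,3-dihydro-1,4-benzodioxin-7-yl]prop-2-enoate | COc1cc([C@@H]2Oc3cc(/C=C/C(=O)OCC)cc(OC)c3O[C@H]2C)cc(OC)c1OC
F6 | step 7 | (2E)-3-[(2S,3S)-5-methoxy-3-methyl-2-(3,4,5-trimethoxyphenyl)-2,3-dihydro-1,4-benzodioxin-7-yl]prop-2-en-1-ol | COc1cc([C@@H]2Oc3cc(/C=C/CO)cc(OC)c3O[C@H]2C)cc(OC)c1OC
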